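Amounts first: in a closed flask I can count how much starting material has left its free form and how much intermediate stands at that moment, before any scheme is drawn. I had to judge birch and oak from two earlier runs.

| flask | starting material | partner | remark | time |
|---|---|---|---|---|
| dawn | 0.030 M | 0.055 M | run made earlier |  |
| dusk | 0.050 M | 0.086 M | run made earlier |  |
| birch | 0.080 M | 0.0800 M |  | 30 h |
| oak | 0.050 M | 0.0550 M |  | 20 h |

1. the flask that ends with the higher amount of intermediate, in percent of the starting material charged, or "neither" when 2 percentage points or less lies between them (birch / oak / neither)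
2. final intermediate, as a percentage of the starting material charged, in birch
3. final intermediate, as a percentage of the starting material charged, in oak

- a reading or a percentage of target counts all its forms, free or not
- a reading of starting material is of its free form alone

| run | time / h | intermediate / % | target / % | starting material / % |
|---|---|---|---|---|
| dawn | 1.00 | 5.5 | 1.8 | 97.6 |
| dawn | 2.00 | 8.5 | 2.2 | 88.7 |
| dawn | 4.00 | 14.8 | 5.0 | 76.3 |
| dawn | 8.00 | 21.9 | 13.8 | 57.8 |
| dawn | 15.0 | 32.0 | 19.2 | 36.3 |
| dusk | 1.33 | 5.6 | 1.8 | 89.8 |
| dusk | 4.00 | 11.6 | 6.9 | 75.1 |
| dusk | 6.00 | 18.0 | 9.1 | 64.5 |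
| dusk | 10.0 | 23.2 | 13.9 | 46.8 |
| dusk | 15.0 | 28.3 | 18.7 | 33.6 |

(standard deviation of a reading: 1 percentage point)

I read the last row of each table. By its last reading dawn had lost 63.7% of its charge from the free form and held 32.0% as intermediate; dusk had lost 66.4% and held 28.3%. That made 50.2% in dawn and 42.6% in dusk. Both charges differed between these runs, so I took the mean, 46.4%, and carried it: the kept share, the intermediate standing per unit of starting material lost, a selectivity on conversion.

The starting-material columns gave 0.0676 h⁻¹ and 0.0727 h⁻¹ as first-order rates, mean 0.0701 h⁻¹. With that rate I reckoned a loss of 87.8% for birch and 75.4% for oak, so my first answer was 40.8% for birch and 35.0% for oak.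

But that share stopped at 15.0 h, and oak's 20 h already runs past it. So I went round once more. I kept the answer up to that time and gave the later loss the share of the last stretch of both runs, 42.8%. My reckoning now put birch at 39.9% and oak at 34.6%. I committed to birch, ahead by 5.3 percentage points, which is more than the margin.

The forecast gave 30.5% for birch and 34% for oak, hence oak, in its words “Oak probably ends higher”, and there my reckoning parted from it.

Birch ended at 48.2% and oak at 37.2%, so birch stood higher. The steps in the flasks were these:

    starting material + target ⇌ idle adduct, settled at all times (K = 120 M⁻¹)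
    partner + intermediate → target (k = 0.00231 M⁻¹ s⁻¹)
    starting material → intermediate (k = 1.56 × 10⁻⁵ s⁻¹)
    partner + target → over-reaction product (k = 2.32 × 10⁻⁴ M⁻¹ s⁻¹)
    2 partner → homo product (k = 0.00143 M⁻¹ s⁻¹)
    intermediate → decomposed reagent (k = 1.41 × 10⁻⁶ s⁻¹)

In birch the partner, the limiting reagent, was down to 0.026% of its charge at 30.0 h. The kept share stood at 57.7% in birch and 50.7% in oak at their ends, against my 46.4%. A further flask, like oak but with c(starting material) 0.085 M, had lost 72.9% of its charge from the free form; my share put on that loss gives 33.8%. That flask held 41.5%, a kept share of 56.9%.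

The runs come from a simulation for an exercise.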